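The runs stem from a simulated flask for an exercise, noise included.

I decide to weigh each given number by what an error in it costs, before I reckon any amount.

| setting | south | south-east | winter | noon | autumn |
|---|---|---|---|---|---|
| L | 24 mM | 72 mM | 36 mM | 36 mM | 36 mM |
| Q | 1 equiv | 1 equiv | 1.00 equiv | 3.00 equiv | 4.00 equiv |
| remark | run made earlier | run made earlier |  |  |  |
| time |  |  | 3.0 h | 3.0 h | 3.0 h |

| run | time / min | J / % | X / % |
|---|---|---|---|
| south | 3.00 | 0.5 | 2.6 |
| south | 6.00 | 0.4 | 4.2 |
| south | 15.0 | 0.9 | 6.1 |
| south | 40.0 | 0.8 | 6.0 |
| south-east | 3.00 | 0.6 | 4.0 |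
| south-east | 6.00 | 0.9 | 5.5 |
| south-east | 15.0 | 1.0 | 6.7 |
| south-east | 40.0 | 1.6 | 6.0 |

(readings scatter by 0.3 percentage points)

1. which of these holds the largest part of the L at the end of winter (X / L / G / J)
2. which of these holds the largest part of the L at the end of noon (X / L / G / J)
3. which of these holds the largest part of the L at the end of autumn (X / L / G / J)
4. final J in noon, as a percentage of the L charged



Time comes first. In south, X reads 2.6 % after 3.00 min and 6.0 % after 40.0 min, which is a fraction 0.433 of its level. South-east, charged 3.00 times as strongly, reads a fraction 0.667 at the same time, higher than south. So in these readings the rise quickens with the charge. I assume that Q reacts in pairs with a partner, and I scale the south time inversely with the Q charged: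

noon: 0.667 min

winter: 2.00 min

This is the rise time, my estimate of the time X needs to reach that first fraction of its level. Set against it, the time given is large:

time given / rise time, noon: 270

So an error in the time of noon costs little.

L comes next. Between south and south-east, X ends at 6.0 % and 6.0 %, and J at 0.8 % and 1.6 %. That gap in J is the difference of two single readings, each with a scatter of 0.3 percentage points, and at 15.0 min the pair reads 0.9 % and 1.0 %, a gap of 0.1 points. So I read most of the gap as scatter, and I expect an error in L to cost little at this charge of Q.

Q comes last. Both runs used 1 equiv, but noon has 3.00 equiv, so no reading shows what Q does. I commit to this: noon is flat long before its end, and its amounts hang on Q.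

The forecast names L, G and G as the largest holders in winter, noon and autumn, and J 5.5 % in noon (2.5 % to 11 %), from “a fast, concentration-independent exchange equilibrium”.

The flask gives L, G and G, with J 4.33 % in noon.

    L + Q ⇌ Z + G (K = 1.10, k = 0.210 M⁻¹ s⁻¹)
    G + Q ⇌ Z + X (K = 0.320, k = 0.100 M⁻¹ s⁻¹)
    X + Q ⇌ Z + J (K = 2.10, k = 0.110 M⁻¹ s⁻¹)
    2 Q → D (k = 0.180 M⁻¹ s⁻¹)
    Z → E (k = 0.0140 s⁻¹)

In noon, J stands at 4.33 % after 1.50 h and 4.33 % after 3.00 h, as the margin of 270 led me to expect, with Q, the limiting reagent, at 0 % of its charge. Winter, whose rise time of 2.00 min is longer than noon's, is as flat: J 0.932 %, then 0.932 %. In noon, the turnover of Z into E reaches its midpoint by 2.05 min, far shorter than the 3.0 h given. That step has 99.0 % of its turnover behind it after 0.300 h, and L + Q into Z + G has 100 % behind it after 1.50 h.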